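**Strategy.** The route rests on reading C4 of the central fisetinidol unit (unit B) as an aldehyde carbon: it is a diarylmethine bonded to C4a of its own resorcinol ring and to C6 of the catechin phloroglucinol ring. In one Lewis acid operation the aldehyde of an acyclic aryl ether closes the pyran ring of unit B (O1, C2, C3, C4, C4a, C8a) by attack of C4a, then C4 ionises and is arylated by the preformed fisetinidol-(4α→8)-catechin, which also sets C4. The precursor is a 3-aryl-3-aryloxy-2-hydroxypropanal whose C2 and C3 come from a Sharpless epoxide opened by the phenol of a unit A–resorcinol adduct. All eleven other rings are already in place.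

Key step: step 11

Remark: (2R,3R)-fustin (3) is assumed to be commercially available as the enantiopure natural product; unit letters are A = outer fisetinidol bonded through C4 to C6 of B, B = central fisetinidol, C = catechin, D = fisetinidol on C8 of C.

Step 1
Reactants: 1 (+)-catechin
Product: 2 5,7,3',4'-tetra-O-benzyl-(+)-catechin
Conditions: BnBr (4.4 equiv), K2CO3, DMF, 0 °C to rt, Ar
Reagents that add atoms: benzyl bromide, BrCc1ccccc1
Why: Williamson ether synthesis in which carbonate deprotonates only the four phenols, the C3 alcohol stays free and no stereocentre is touched.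

Step 2
Reactants: 3 (2R,3R)-fustin
Product: 4 7,3',4'-tri-O-benzylfustin
Conditions: BnBr (3.3 equiv), K2CO3, DMF, rt, Ar
Reagents that add atoms: benzyl bromide, BrCc1ccccc1
Why: Williamson ether synthesis under mild, oxygen-free carbonate conditions so that the base-sensitive trans-dihydroflavonol should neither epimerise nor oxidise while its three phenols are benzylated.

Step 3
Reactants: 4 7,3',4'-tri-O-benzylfustin
Product: 5 (2R,3S,4R)-7-benzyloxy-2-[3,4-bis(benzyloxy)phenyl]chromane-3,4-diol
Conditions: NaBH4, THF/EtOH, 0 °C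
Reagents that add atoms: none
Why: Borohydride reduction of the C4 ketone in which axial hydride delivery to the 2,3-trans-dihydroflavonol should give mainly the equatorial C4 alcohol (3,4-trans), a centre that is in any case erased when C4 ionises in steps 4 and 5.

Step 4
Reactants: 5 tri-O-benzyl flavan-3,4-diol; 2 tetra-O-benzylcatechin
Product: 6 hepta-O-benzyl fisetinidol-(4α→8)-catechin
Conditions: Sc(OTf)3 (10 mol%), 2 (4 equiv), CH2Cl2/MeCN, −20 to 0 °C
Reagents that add atoms: none
Why: Lewis acid-catalysed dehydrative Friedel-Crafts alkylation (flavan-3,4-diol condensation) in which the C4 hydroxyl, flanked by an ortho and a para ring oxygen, ionises to the flavan-4-yl cation and excess 2 captures it through C8, its more accessible phloroglucinol position, anti to the C3 hydroxyl so that the new C4 stereocentre should be 3,4-trans.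

Step 5
Reactants: 5 tri-O-benzyl flavan-3,4-diol; 7 resorcinol
Product: 8 (2R,3S,4R)-7-benzyloxy-2-[3,4-bis(benzyloxy)phenyl]-4-(2,4-dihydroxyphenyl)chroman-3-ol
Conditions: Sc(OTf)3 (10 mol%), 7 (8 equiv), MeCN/CH2Cl2, −20 to 0 °C
Reagents that add atoms: none
Why: The same dehydrative Friedel-Crafts alkylation, in which excess resorcinol attacks the flavan-4-yl cation through its C4 (para to one hydroxyl and ortho to the other, C2 being flanked twice) and anti to the C3 hydroxyl, setting the 3,4-trans C4 stereocentre, with any 3,4-cis epimer to be removed by chromatography.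

Step 6
Reactants: 9 3,4-bis(benzyloxy)benzaldehyde
Product: 10 ethyl (E)-3-[3,4-bis(benzyloxy)phenyl]prop-2-enoate
Conditions: (EtO)2P(O)CH2CO2Et, NaH, THF, 0 °C to rt
Reagents that add atoms: triethyl phosphonoacetate, CCOC(=O)CP(=O)(OCC)OCC
Why: Horner-Wadsworth-Emmons olefination with a stabilised phosphonate anion, which should give the (E)-cinnamate.

Step 7
Reactants: 10 ethyl (E)-cinnamate
Product: 11 (E)-3-[3,4-bis(benzyloxy)phenyl]prop-2-en-1-ol
Conditions: iBu2AlH, CH2Cl2, −78 to 0 °C
Reagents that add atoms: none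
Why: Aluminium hydride 1,2-reduction of the unsaturated ester to the allylic alcohol, leaving the alkene and the benzyl ethers untouched.

Step 8
Reactants: 11 (E)-allylic alcohol
Product: 12 [(2S,3S)-3-[3,4-bis(benzyloxy)phenyl]oxiran-2-yl]methanol
Conditions: Ti(OiPr)4 (10 mol%), L-(+)-diethyl tartrate (12 mol%), tBuOOH, 4 Å MS, CH2Cl2, −25 °C
Reagents that add atoms: tert-butyl hydroperoxide, CC(C)(C)OO
Why: Katsuki-Sharpless asymmetric epoxidation, in which the L-(+)-tartrate titanium complex delivers oxygen to the alkene face that gives the (2S,3S)-trans-epoxy alcohol, while catalytic loading, sieves and low temperature limit opening of the electron-rich aryl epoxide.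

Step 9
Reactants: 8 unit A–resorcinol adduct; 12 (2S,3S)-epoxy alcohol
Product: 14 O-benzylated (2S,3R)-3-aryl-3-aryloxypropane-1,2-diol, via phenol diol 13 (not isolated)
Conditions: Cs2CO3, DMF, 50 °C; then BnBr (1.3 equiv), rt
Reagents that add atoms: benzyl bromide, BrCc1ccccc1
Why: Phenoxide SN2 opening of the aryl glycidol at its benzylic carbon with inversion sets the R aryl ether centre (future C2 of unit B) next to the untouched S carbinol (future C3), the hydroxyl para to the flavanyl group reacting because the other is shielded by that bulky ortho substituent, which is then capped by Williamson benzylation.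

Step 10
Reactants: 14 benzylated diol
Product: 15 (2R,3R)-3-aryl-3-aryloxy-2-hydroxypropanal
Conditions: TEMPO (10 mol%), PhI(OAc)2 (1.1 equiv), CH2Cl2, 0 °C to rt
Reagents that add atoms: none
Why: Nitroxyl-catalysed (TEMPO) oxidation, which is selective for the primary alcohol over the two secondary ones and should stop at the aldehyde under anhydrous, non-basic conditions that leave the α-stereocentre intact.

Step 11
Reactants: 15 hydroxy aldehyde; 6 hepta-O-benzyl fisetinidol-(4α→8)-catechin
Product: 17 trideca-O-benzyl ether of the target tetraflavanoid, via flavan-3,4-diol 16 (not isolated)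
Conditions: Sc(OTf)3 (20 mol%), 6 (1.2 equiv), 4 Å MS, CH2Cl2/MeCN, −40 to 0 °C
Reagents that add atoms: none
Why: Proposed new method: the sequence is a cross bis-arylation of an aldehyde carbon, whose closest known reaction types are the acid-mediated cyclisation of 3-aryloxypropanals or their acetals to chroman-4-ols and the Lewis acid condensation of benzylated flavan-3,4-diols with flavan-3-ols, here merged on an α-hydroxy-β-aryloxy aldehyde for which the combination has not been shown. Sc(OTf)3 chelates the hydroxy aldehyde of 15, the tethered resorcinol diether ring attacks the carbonyl carbon through its position para to the benzyloxy group (future C4a) and closes the pyran ring of unit B by a 6-exo-trig Friedel-Crafts hydroxyalkylation to give carbinol 16, whose C4 hydroxyl, flanked by an ortho and a para ring oxygen, ionises to the flavan-4-yl cation that C6 of the catechin unit of 6 captures. C2 and C3 of unit B are already set in steps 8 and 9, so C4 is the only new stereocentre: the arene adds to the half-chair cation anti to the C3 hydroxyl and all three substituents end up equatorial (2,3-trans-3,4-trans), both C4 epimers of 16 converging on the same cation. Regioselectivity of the ring closure rests on the position para to the benzyloxy group being open while the one between the two oxygens is flanked twice, and site selectivity in 6 rests on C6 being the only unsubstituted carbon of its phloroglucinol-type ring, far more nucleophilic than any resorcinol-type or catechol ring present. The acyclic benzylic aryl ether bond C2-O1 should survive because its cation would have only one para oxygen and sits next to the electron-withdrawing hydroxy aldehyde unit, so that carbonyl activation and ionisation at C4 are faster at low temperature. If 6 adds to the aldehyde first, the resulting carbinol ionises and ring closure through a chair transition state leads to the same all-equatorial product.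

Step 12
Reactants: 17 trideca-O-benzyl tetraflavanoid
Product: 18 fisetinidol-(4α→6)-fisetinidol-(4α→6)-[fisetinidol-(4α→8)]-catechin (CNP0263622.1)
Conditions: H2 (1 atm), Pd(OH)2/C, THF/MeOH/H2O, rt
Reagents that add atoms: none
Why: Catalytic hydrogenolysis of the thirteen aryl benzyl ethers under neutral ambient-pressure conditions, under which the cyclic benzylic C2-O1 ethers and the C4-aryl bonds of oligomeric flavan-3-ols should persist, so that no stereocentre is affected.

**Compound list**

1 | (+)-catechin, (2R,3S)-2-(3,4-dihydroxyphenyl)chromane-3,5,7-triol | Oc1cc(O)c2c(c1)O[C@H](c1ccc(O)c(O)c1)[C@@H](O)C2 | starting material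
2 | 5,7,3',4'-tetra-O-benzyl-(+)-catechin, (2R,3S)-5,7-bis(benzyloxy)-2-[3,4-bis(benzyloxy)phenyl]chroman-3-ol | c1ccccc1COc1cc(OCc3ccccc3)c2c(c1)O[C@H](c1ccc(OCc3ccccc3)c(OCc3ccccc3)c1)[C@@H](O)C2 | intermediate
3 | (2R,3R)-fustin, (2R,3R)-2-(3,4-dihydroxyphenyl)-3,7-dihydroxychroman-4-one | Oc1ccc2c(c1)O[C@H](c1ccc(O)c(O)c1)[C@@H](O)C2=O | starting material
4 | 7,3',4'-tri-O-benzylfustin, (2R,3R)-7-benzyloxy-2-[3,4-bis(benzyloxy)phenyl]-3-hydroxychroman-4-one | c1ccccc1COc1ccc2c(c1)O[C@H](c1ccc(OCc3ccccc3)c(OCc3ccccc3)c1)[C@@H](O)C2=O | intermediate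
5 | (2R,3S,4R)-7-benzyloxy-2-[3,4-bis(benzyloxy)phenyl]chromane-3,4-diol (2,3-trans-3,4-trans) | c1ccccc1COc1ccc2c(c1)O[C@H](c1ccc(OCc3ccccc3)c(OCc3ccccc3)c1)[C@@H](O)[C@@H]2O | intermediate
6 | hepta-O-benzyl fisetinidol-(4α→8)-catechin: compound 2 carrying at C8 the (2R,3S,4S)-7-benzyloxy-2-[3,4-bis(benzyloxy)phenyl]-3-hydroxychroman-4-yl group (3,4-trans), C6 unsubstituted | c1c(OCc5ccccc5)c2c(c([C@@H]3c4ccc(OCc5ccccc5)cc4O[C@H](c4ccc(OCc5ccccc5)c(OCc5ccccc5)c4)[C@H]3O)c1OCc6ccccc6)O[C@H](c1ccc(OCc3ccccc3)c(OCc3ccccc3)c1)[C@@H](O)C2 | intermediate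
7 | resorcinol (benzene-1,3-diol) | Oc1cccc(O)c1 | starting material
8 | (2R,3S,4R)-7-benzyloxy-2-[3,4-bis(benzyloxy)phenyl]-4-(2,4-dihydroxyphenyl)chroman-3-ol (2,3-trans-3,4-trans) | c1ccccc1COc1ccc2c(c1)O[C@H](c1ccc(OCc3ccccc3)c(OCc3ccccc3)c1)[C@@H](O)[C@@H]2c1ccc(O)cc1O | intermediate
9 | 3,4-bis(benzyloxy)benzaldehyde | O=Cc1ccc(OCc2ccccc2)c(OCc2ccccc2)c1 | starting material
10 | ethyl (E)-3-[3,4-bis(benzyloxy)phenyl]prop-2-enoate | CCOC(=O)/C=C/c1ccc(OCc2ccccc2)c(OCc2ccccc2)c1 | intermediate
11 | (E)-3-[3,4-bis(benzyloxy)phenyl]prop-2-en-1-ol | OC/C=C/c1ccc(OCc2ccccc2)c(OCc2ccccc2)c1 | intermediate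
12 | [(2S,3S)-3-[3,4-bis(benzyloxy)phenyl]oxiran-2-yl]methanol (trans) | OC[C@@H]1O[C@H]1c1ccc(OCc2ccccc2)c(OCc2ccccc2)c1 | intermediate
13 | (2S,3R)-3-[3,4-bis(benzyloxy)phenyl]-3-[3-hydroxy-4-(flavan-4-yl)phenoxy]propane-1,2-diol, the flavan-4-yl group being that of 8 with unchanged configuration | c1ccccc1COc1ccc2c(c1)O[C@H](c1ccc(OCc3ccccc3)c(OCc3ccccc3)c1)[C@@H](O)[C@@H]2c1ccc(O[C@H](c2ccc(OCc3ccccc3)c(OCc3ccccc3)c2)[C@@H](O)CO)cc1O | intermediate
14 | (2S,3R)-3-[3,4-bis(benzyloxy)phenyl]-3-[3-benzyloxy-4-(flavan-4-yl)phenoxy]propane-1,2-diol, flavan-4-yl group as in 8 | c1ccccc1COc1ccc2c(c1)O[C@H](c1ccc(OCc3ccccc3)c(OCc3ccccc3)c1)[C@@H](O)[C@@H]2c1ccc(O[C@H](c2ccc(OCc3ccccc3)c(OCc3ccccc3)c2)[C@@H](O)CO)cc1OCc4ccccc4 | intermediate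
15 | (2R,3R)-3-[3,4-bis(benzyloxy)phenyl]-3-[3-benzyloxy-4-(flavan-4-yl)phenoxy]-2-hydroxypropanal, flavan-4-yl group as in 8 | c1ccccc1COc1ccc2c(c1)O[C@H](c1ccc(OCc3ccccc3)c(OCc3ccccc3)c1)[C@@H](O)[C@@H]2c1ccc(O[C@H](c2ccc(OCc3ccccc3)c(OCc3ccccc3)c2)[C@@H](O)C=O)cc1OCc4ccccc4 | intermediate
16 | hexa-O-benzyl fisetinidol-(4α→6)-flavan-3,4-diol: unit B closed as a 2,3-trans chromane-3,4-diol (2R,3S), both C4 epimers, carrying unit A at C6 | c1ccccc1COc1ccc2c(c1)O[C@H](c1ccc(OCc3ccccc3)c(OCc3ccccc3)c1)[C@@H](O)[C@@H]2c1cc2c(cc1OCc4ccccc4)O[C@H](c1ccc(OCc3ccccc3)c(OCc3ccccc3)c1)[C@@H](O)C2O | intermediate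
17 | trideca-O-benzyl ether (all thirteen phenols) of fisetinidol-(4α→6)-fisetinidol-(4α→6)-[fisetinidol-(4α→8)]-catechin, every unit 2,3-trans, every interflavan bond 3,4-trans | c1ccccc1COc1ccc2c(c1)O[C@H](c1ccc(OCc3ccccc3)c(OCc3ccccc3)c1)[C@@H](O)[C@@H]2c1cc2c(cc1OCc4ccccc4)O[C@H](c1ccc(OCc3ccccc3)c(OCc3ccccc3)c1)[C@@H](O)[C@@H]2c1c(OCc5ccccc5)c2c(c([C@@H]3c4ccc(OCc5ccccc5)cc4O[C@H](c4ccc(OCc5ccccc5)c(OCc5ccccc5)c4)[C@H]3O)c1OCc6ccccc6)O[C@H](c1ccc(OCc3ccccc3)c(OCc3ccccc3)c1)[C@@H](O)C2 | intermediate
18 | fisetinidol-(4α→6)-fisetinidol-(4α→6)-[fisetinidol-(4α→8)]-catechin (unit A 2R,3S,4R; unit B 2R,3S,4S; unit C 2R,3S; unit D 2R,3S,4S), CNP0263622.1 | Oc1ccc2c(c1)O[C@H](c1ccc(O)c(O)c1)[C@@H](O)[C@@H]2c1cc2c(cc1O)O[C@H](c1ccc(O)c(O)c1)[C@@H](O)[C@@H]2c1c(O)c2c(c([C@@H]3c4ccc(O)cc4O[C@H](c4ccc(O)c(O)c4)[C@H]3O)c1O)O[C@H](c1ccc(O)c(O)c1)[C@@H](O)C2 | target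

**Step count.** Total: 12 steps. Longest linear sequence: 7 steps (3 → 4 → 5 → 8 → 14 → 15 → 17 → 18; the branch from 9 is equally long).

**Steps most likely to fail**

1. Step 11 (Proposed new method). Process at risk: ionisation of the acyclic benzylic aryl ether, hydride-shift isomerisation of the hydroxy aldehyde or intermolecular oligomerisation may outrun ring closure, and capture at the hindered C6 of 6 may be slower than elimination of the cation. Fallback with known chemistry, storing a leaving group at C4: setting out from 15, acetalisation with HC(OMe)3 and pyridinium p-toluenesulfonate in MeOH should give the dimethyl acetal F1. Catalytic SnCl4 in CH2Cl2 at −78 °C should then cyclise it by oxocarbenium Friedel-Crafts alkylation, without external nucleophile, to the 4-methoxyflavan-3-ol F2. Activation of F2 with TMSOTf at −78 °C in the presence of 6 (4-alkoxyflavan coupling) comes back to the route at 17.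

2. Step 9. Process at risk: alkylation at the hindered phenol or at both phenols, and Payne rearrangement followed by opening at the non-benzylic carbon. Fallback that differentiates the phenols by protecting groups: setting out from 8, bulky TIPSCl with imidazole should silylate only the unhindered phenol to give the silyl ether F3. Benzylation of the remaining phenol (BnBr, K2CO3, acetone) gives the benzyl silyl diether F4, and Bu4NF in THF releases the single free phenol F5. This phenol is joined with 12 under the first-stage conditions of step 9 and comes back at 14.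

3. Step 10. Process at risk: glycol cleavage of the 1,2-diol by the iodine reagent, over-oxidation, and epimerisation or β-elimination of the free hydroxy aldehyde on isolation. Fallback through silyl ethers: setting out from 14, TESOTf with 2,6-lutidine should silylate all three alcohols to the tris(triethylsilyl) ether F6. Swern conditions ((COCl)2, DMSO, then Et3N, −78 to −30 °C) should convert the primary silyl ether directly into the aldehyde while the secondary silyl ethers persist, giving the bis(triethylsilyl) aldehyde F7. HF·pyridine in THF at 0 °C then removes the two silyl groups just before use and comes back at 15.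

Further compounds
F1 | step 11 | dimethyl acetal of 15, (2R,3R)-3-aryl-3-aryloxy-1,1-dimethoxypropan-2-ol | c1ccccc1COc1ccc2c(c1)O[C@H](c1ccc(OCc3ccccc3)c(OCc3ccccc3)c1)[C@@H](O)[C@@H]2c1ccc(O[C@H](c2ccc(OCc3ccccc3)c(OCc3ccccc3)c2)[C@@H](O)C(OC)OC)cc1OCc4ccccc4
F2 | step 11 | 4-methoxy analogue of 16 (4-O-methyl ether, both C4 epimers) | c1ccccc1COc1ccc2c(c1)O[C@H](c1ccc(OCc3ccccc3)c(OCc3ccccc3)c1)[C@@H](O)[C@@H]2c1cc2c(cc1OCc4ccccc4)O[C@H](c1ccc(OCc3ccccc3)c(OCc3ccccc3)c1)[C@@H](O)C2OC
F3 | step 9 | 8 with the phenol para to the flavanyl group as triisopropylsilyl ether | c1ccccc1COc1ccc2c(c1)O[C@H](c1ccc(OCc3ccccc3)c(OCc3ccccc3)c1)[C@@H](O)[C@@H]2c1ccc(O[Si](C(C)C)(C(C)C)C(C)C)cc1O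
F4 | step 9 | F3 with the phenol ortho to the flavanyl group as benzyl ether | c1ccccc1COc1ccc2c(c1)O[C@H](c1ccc(OCc3ccccc3)c(OCc3ccccc3)c1)[C@@H](O)[C@@H]2c1ccc(O[Si](C(C)C)(C(C)C)C(C)C)cc1OCc4ccccc4
F5 | step 9 | (2R,3S,4R)-7-benzyloxy-2-[3,4-bis(benzyloxy)phenyl]-4-(2-benzyloxy-4-hydroxyphenyl)chroman-3-ol | c1ccccc1COc1ccc2c(c1)O[C@H](c1ccc(OCc3ccccc3)c(OCc3ccccc3)c1)[C@@H](O)[C@@H]2c1ccc(O)cc1OCc4ccccc4
F6 | step 10 | tris(triethylsilyl) ether of 14 (both diol oxygens and the C3 oxygen of unit A) | c1ccccc1COc1ccc2c(c1)O[C@H](c1ccc(OCc3ccccc3)c(OCc3ccccc3)c1)[C@@H](O[Si](CC)(CC)CC)[C@@H]2c1ccc(O[C@H](c2ccc(OCc3ccccc3)c(OCc3ccccc3)c2)[C@@H](O[Si](CC)(CC)CC)CO[Si](CC)(CC)CC)cc1OCc4ccccc4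
F7 | step 10 | bis(triethylsilyl) ether of 15 (α-silyloxy aldehyde, unit A C3 silyl ether) | c1ccccc1COc1ccc2c(c1)O[C@H](c1ccc(OCc3ccccc3)c(OCc3ccccc3)c1)[C@@H](O[Si](CC)(CC)CC)[C@@H]2c1ccc(O[C@H](c2ccc(OCc3ccccc3)c(OCc3ccccc3)c2)[C@@H](O[Si](CC)(CC)CC)C=O)cc1OCc4ccccc4
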